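**Early times.** For hours Q barely rises above the scatter: ash ends at 0.3 % and alder at 0.8 %. By 4.00 h, however, larch shows 9.9 % and cedar 4.9 %. I read this as Q making more Q (autocatalysis), so the rate to follow is the rate per Q, g.

| setting | ash | alder | larch | cedar | theta | delta | gamma | eta |
|---|---|---|---|---|---|---|---|---|
| L | 0.013 M | 0.026 M | 0.059 M | 0.050 M | 0.012 M | 0.030 M | 0.050 M | 0.025 M |
| X | 5 mM | 5 mM | 5 mM | 4.7 mM | 8.00 mM | 15.0 mM | 5.00 mM | 3.00 mM |
| remark | run made earlier | run made earlier | run made earlier | run made earlier |  |  |  |  |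
| time |  |  |  |  | 8.0 h | 8.0 h | 8.0 h | 8.0 h |

| run | time / h | Q / % | L / % |
|---|---|---|---|
| ash | 0.333 | 0.2 | 93.5 |
| ash | 0.667 | 0 | 87.2 |
| ash | 1.50 | 0 | 76.1 |
| ash | 4.00 | 0.3 | 59.2 |
| alder | 1.00 | 0.6 | 80.4 |
| alder | 2.00 | 0 | 71.4 |
| alder | 3.00 | 0.3 | 65.4 |
| alder | 4.00 | 0.8 | 60.5 |
| larch | 0.500 | 0.5 | 86.7 |
| larch | 1.33 | 1.2 | 72.4 |
| larch | 2.50 | 1.1 | 59.5 |
| larch | 4.00 | 9.9 | 43.2 |
| cedar | 0.333 | 1.4 | 89.6 |
| cedar | 0.667 | 0 | 83.5 |
| cedar | 1.50 | 0.4 | 72.5 |
| cedar | 4.00 | 4.9 | 49.4 |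

(scatter of a reading: 0.5 percentage points)

- the numbers in the tables scatter with a standard deviation of 0.5 percentage points

* ranking by amount of Q, in percent of the L charged, from high to low, at 8.0 h (theta / delta / gamma / eta)
* the same order at 30 h (theta / delta / gamma / eta)
* the amount of Q, in percent of the L charged of the flask you put first, at 8.0 h
* the amount of Q, in percent of the L charged of the flask you put last, at 8.0 h

**Starting rate.** I assume that X, the limiting reagent, claims its own charge of L. Call the L charged beyond the X charged free L, F = c(L) − c(X), which in eta is 22.0 mM, and take g proportional to F. Larch has 8.70 mM more F than cedar and shows 2.02 times its Q. Scaled up, that gives gamma, with F of 45.0 mM, a g of 0.909 h⁻¹. Two noisy readings carry this, so it is rough.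

**What slows it.** In cedar, nearly gamma's twin, L plus Q at 4.00 h is 54.3 %. The missing 45.7 % is more than the 9.40 % that X can claim, so another loss takes L as well. Let C be that L plus Q. The rate per Q then shrinks by the factor 1 − Q/C, and integration makes Q/(C − Q) grow as exp(gt). From cedar's 0.0992, the remaining 4.00 h multiply this by 38.0. My figure for gamma is therefore 42.9 %, with the factor down to 0.210.

**Ranking.** F rises from theta at 4.00 mM through delta at 15.0 mM and eta at 22.0 mM to gamma at 45.0 mM. With g taken proportional to F, gamma's g is 11.2 times theta's.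

**The forecast.** It gives gamma > eta > delta > theta at 8.0 h and gamma > eta > delta > theta at 30 h, with 25 % on top (range 14 % to 40 %) and 0.3 % last. Its ground is that “X looks like a scavenger or inhibitor that must be used up first”. My order for 8.0 h is the same, but my top figure is higher.

**The result.**

    L + Q → 2 Q (k = 0.0120 M⁻¹ s⁻¹)
    L → Q (k = 8.20 × 10⁻⁸ s⁻¹)
    L + X → E (k = 0.0110 M⁻¹ s⁻¹)
    2 L → Z (k = 4.90 × 10⁻⁴ M⁻¹ s⁻¹)

At 8.0 h, gamma gives 45.0 % and theta 0.418 %, in the order gamma > eta > delta > theta; at 30 h the order is eta > gamma > delta > theta. At 8.00 h, gamma still has 4.34 % as L, while Z holds 40.7 % of the L charged. Now take a neighbour of theta, charged with 0.030 M of L and the same 8.00 mM of X. Its F is 22.0 mM, equal to eta's 22.0 mM. At 8.00 h the neighbour holds 2.42 mM of Q, and eta holds 2.30 mM.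

All runs are simulated on assumed constants; scatter was added.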